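The data are calculated for substances that don't exist; noise was put on by code.

If Monday's run is this very flask followed so far, the chair opened, then its earliest readings should already answer for 4.0 h.

| flask | starting material | gas | remark | time |
|---|---|---|---|---|
| Monday's | 0.50 M | 200 mM (held) | the very flask that is asked about, followed so far |  |
| flask | 0.50 M | 200 mM (held) |  | 15 d |

- Monday's (time / d: isomer of the product / %, target / %): 0.250: 5.5, 15.7; 0.333: 7.5, 22.4; 0.500: 12.5, 32.2; 0.833: 17.6, 43.6; 1.25: 21.6, 43.0; 2.08: 25.0, 31.3; 3.00: 26.3, 20.7

(readings scatter by 0.5 percentage points)

- at the start none of the gas is in solution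

- share of isomer of the product in isomer of the product plus target at 4.0 h
- share of isomer of the product in isomer of the product plus target at 15 d
- which of isomer of the product and target there is more of at 15 d

The first speaker pooled the readings at 0.250 d and 0.333 d and obtained 25.4% for the early share, meaning isomer of the product over isomer plus target in the earliest readings, which is the usual selectivity. The second speaker put that answer back in: if the share held for the whole charge, the isomer should level off near that same figure of the charge. Monday's isomer reading at 3.00 d is 26.3%, a gap of 0.90 percentage points against a scatter of 0.5 points, so she kept the early share for 4.0 h. The third speaker took the target's fall between the last two readings, 0.449 d⁻¹, and carried it to 15 d, which leaves 0.0941% of target and a share of 99.6%.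

The forecast, made separately, gave 25.5% (range 21% to 30%) and 99.5% (range 93% to 100%), with isomer of the product ahead, and it said the isomer looks like “a parallel, stable branch”.

The flask gives 25.0% and 96.1%, with isomer of the product ahead, 22.8% to 0.930% of target, so the forecast held on each mark.

    starting material + partner → intermediate + released group (k = 2.30 L mol⁻¹ h⁻¹)
    intermediate ⇌ target (K = 8.40, k = 0.0620 h⁻¹)
    intermediate ⇌ isomer of the product (K = 17.0, k = 0.0200 h⁻¹)
    partner + target → over-reaction product (k = 0.110 L mol⁻¹ h⁻¹)
    gas ⇌ partner, rate k5*(csat - [partner]) (kL = 2.20 h⁻¹)

The meeting had taken the isomer in this flask as level at 25.4% of the charge, but the isomer stands at 26.2% at 7.50 d and then falls to 22.8% at 15 d. The target's 0.930% at 15 d is more than the 0.0941% reckoned, and the share of this flask stands 3.5 points below the reckoned 99.6%, inside the forecast's range. The same reckoning on the neighbouring flask, charged with 0.12 M of starting material, puts 25.4% of its charge, 30.5 mM, into isomer. It gives 25.1% at 4.0 h and 96.1% at 15 d, and its isomer ends at 22.7% of its charge, or 27.2 mM.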